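## Structural features

The target is monocyclic: a cyclohexa-1,3-diene (ring carbons C1–C6, alkenes C1=C2 and C3=C4) with one exocyclic carbon, C7, on C1. C7 is a benzoyloxymethyl group, C5 carries a second benzoate, and C6, which lies between these two acylated positions, keeps a free secondary hydroxyl. C5 and C6 are the only stereocentres; they are adjacent, both R, and their oxygens sit on opposite faces of the ring (trans). The compound is a masked arene: loss of benzoic acid or water across C5/C6 gives a benzene ring, the C5 benzoate is allylic to the whole diene and ionises easily, and the benzoyl group can move from O5 to the free O6 under base. The real difficulty is therefore threefold: to build an oxygenated cyclohexadiene without conditions that aromatise it, to set C6 trans to C5 in one enantiomeric series, and to acylate O5 and O7 while the hydroxyl between them stays free. The feature that the plan exploits is that C6 is a carbinol bonded to C1, that C1 is the α-carbon of a one-carbon acyl unit (C7, taken at the ester level), and that its alkene C1=C2 runs on into C3=C4. This is the pattern of a Morita–Baylis–Hillman adduct closed into a ring, so the C1–C6 bond can be made from an open-chain formyl dienoate whose only stereocentre is C5.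

## Logic of the disconnections

15 to 14: the O6–Si bond is cut last. A free O6 next to the O5 benzoate is the arrangement most prone to acyl migration and aromatisation, so it is exposed only in the final step. The gain is that both benzoates can be put on with no selectivity question. The demand is a fluoride source that is neither basic nor strongly acidic.

14 to 13: the two acyl C–O bonds at O5 and O7 are cut together. With O6 blocked, a diol remains in which both free hydroxyls are to be acylated, so one operation serves for both. The demand is acylation conditions that do not move silicon from O6 to O5.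

13 to 12 to 10 (through 11): the O5–Si bond is restored and C7 is returned from the alcohol to the ester level. The ester is what activates C1 for ring formation, and the labile silyl group on O5 is the one the open-chain chemistry needs. The forward demands are a clean 1,2-reduction of a dienoate and removal of a triethylsilyl ether beside a tert-butyldimethylsilyl ether on the neighbouring oxygen.

10 to 9: the O6–Si bond of the robust silyl ether is cut, giving the hydroxy ester as it leaves the ring closure. The forward step must silylate a hindered carbinol without a base able to remove the C5 hydrogen, which is vinylogously acidic through the dienoate.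

9 to 8: the C1–C6 bond is cut. This removes the ring and the C6 stereocentre at once and leaves an acyclic (2E,4Z)-dienoate with an aldehyde at C6 and a single stereocentre, C5. The forward step must make the phosphine add at C2 and not at C4, must close trans, and must not epimerise the aldehyde α-carbon C5. The O5 substituent is triethylsilyl because the same group allows the aldehyde to be released by direct oxidation of a primary silyl ether, is bulky enough to steer the aldol step, and can later be removed selectively.

8 to 7 to 6 to 5: the aldehyde C6 is traced to a primary silyl ether, the two silyl ethers to a diol, and the diol to an acetonide. The aldehyde is too labile to carry, so it is revealed in the step immediately before cyclisation. The acetonide stores both oxygens through the C–C bond-forming steps. The demand is an oxidation that distinguishes the primary from the secondary silyl ether under conditions that do not epimerise C5.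

5 to 4: the C3=C4 cis alkene is traced to an alkyne. The Z geometry that ring closure needs is obtained most reliably by syn addition of hydrogen. The demand is to stop at the diene stage.

4 to 2 and 3: the C2–C3 bond (sp2–sp) is cut. This divides the chain into a three-carbon acrylate piece (C7, C1, C2) and a four-carbon chiral piece (C3 to C6). The coupling must retain the E geometry of C1=C2 and must not touch the acetonide.

2 to 1: the C3≡C4 bond is cut by a one-carbon homologation, C3 coming from a diazophosphonate. The chiral four-carbon piece is thereby reduced to a three-carbon chiral-pool aldehyde. The demand is that the α-alkoxy aldehyde is not racemised.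

## Other disconnections considered

Alternative 1: The cut is the C1–C7 bond, with the one-carbon unit delivered from a silicon tether on O6.
- Forward route: the C2-symmetric (1R,2R)-cyclohexa-3,5-diene-1,2-diol A1 would be mono-benzoylated (its two hydroxyls are homotopic, so only one product is possible) and silylated to (1R,6R)-6-{[(iodomethyl)dimethylsilyl]oxy}cyclohexa-2,4-dien-1-yl benzoate A2.
- Key step: with Pd(OAc)2, a bisphosphine and visible light, photoexcited zerovalent palladium would homolyse the C–I bond. The silylmethyl radical would add to C1 in a 5-exo-trig closure, and loss of the hydrogen on C1 would regenerate the C1=C2–C3=C4 diene in the oxasilacycle A3. Tamao–Fleming oxidation of the C7–Si bond and benzoylation of the primary hydroxyl would finish.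
- In its favour: both stereocentres come with A1 and no new one is formed, so there is no diastereoselectivity question, which is better than the chosen plan. The O5 benzoate is placed at the start without any temporary group. The sequence is about five operations from A1, clearly shorter.
- Against it here: enantiopure A1 is not an ordinary catalogue compound and is itself an arene hydrate that dehydrates easily. The key step places low-valent palladium beside a benzoate that is allylic to a diene, so Tsuji–Trost ionisation and aromatisation compete with the radical path. The allyl radical formed after addition at C1 can lose hydrogen from C5 as well as from C1. The basic peroxide of the Tamao step meets a benzoate next to a freshly freed hydroxyl.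
- Comparison: the two plans are equal in forming the diene inside the key step. The alternative is better in step count and stereochemical simplicity. The chosen plan is better in supply of the chiral starting material, in keeping transition metals away from the dienyl ester, and in delaying the benzoates until the ring is secure.

Alternative 2: The cuts are C1–C2 and C5–C6, a Diels–Alder disconnection made after formally returning an amine to C2.
- Forward key step: a chiral dienamine such as (1E,3E)-4-[(2R,5R)-2,5-diphenylpyrrolidin-1-yl]buta-1,3-dien-1-yl benzoate A4 would add to (E)-3-[(triisopropylsilyl)oxy]prop-2-enal A5. It is drawn with one antipode of the amine; which antipode leads to the 5R,6R series would have to follow from the facial model. The amine-bearing terminus C2 bonds to the formyl-bearing C1 and the benzoyloxy terminus C5 to the silyloxy carbon C6. β-Elimination of the amine from C2 would then give the dienal A6.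
- Completion: reduction of the formyl group (NaBH4, CeCl3·7H2O), benzoylation of O7 and desilylation, three operations.
- In its favour: the route is convergent. Ring, both stereocentres, the diene and the O5 benzoate appear in one step. The trans relationship follows from the E geometry of both partners through a formyl-endo transition state. O5 never needs a temporary group. On convergence and step count it is better than the chosen plan.
- Against it here: A5 is a vinylogous formate and a poor dienophile. The C5–C6 bond must join two oxygen-bearing carbons. The dienamine must be made and held E at C4=C5. A6 and the amino aldehyde before it are one elimination of benzoic acid or silanol away from a benzaldehyde. The absolute configuration rests on induction from a remote auxiliary rather than on a purchased stereocentre.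
- Comparison: equal in that the trans relationship comes from a cyclic transition state. The alternative is better in convergence and step economy. The chosen plan is better in certainty of absolute configuration and in the reactivity of its intramolecular closure.

Alternative 3: The cut is the bond between the carbons that become C2 and C6 in a bicyclo[3.1.0]hexane, so the six-membered ring is traced to a cyclopentene plus one carbon that becomes C1.
- Forward route: the C2-symmetric (3R,5R)-3,5-bis[(tert-butyldimethylsilyl)oxy]cyclopent-1-ene A7 would take up dibromocarbene (CHBr3, KOtBu) to give the dibromocyclopropane A8; either face gives the same compound.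
- Key step: AgBF4 in buffered aqueous acetone would ionise one C–Br bond with disrotatory opening to a 2-bromocyclohexenyl cation. Water would add at C6 anti to the C5 silyl ether to give (1S,4R,6R)-2-bromo-4,6-bis[(tert-butyldimethylsilyl)oxy]cyclohex-2-en-1-ol A9.
- In its favour: the symmetry removes every regiochemical question, since the alkene faces and the two cation termini are equivalent. The reactions are robust and run on intermediates with no epimerisable centre, which is better than the sensitive aldehyde of the chosen plan. The trans C5/C6 relationship is substrate-controlled, equal to the chosen plan. The C1 bromide is a handle for C7.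
- Against it here: A9 lacks C7 and the C3=C4 alkene and carries an extra oxygen on C3. That oxygen must be eliminated late, exactly when aromatisation threatens most. The two silyl ethers, equivalent in A7, are different in A9 and must be told apart, in addition to O6. Enantiopure A7 must itself be prepared.
- Comparison: in step economy the alternative is expected to be no shorter and probably longer. Structurally it is less direct, because three functions of its key-step product need re-working, whereas the chosen closure delivers ring, diene, both oxygens and C7 in place.

Key step: step 7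

Assumption: target locants C1–C7 are used for every intermediate in the discussion, also where the systematic name of an open-chain compound numbers the chain from the ester carbon. The formyl carbon of 1 becomes C4 and its CH2O carbon becomes C6, so the S aldehyde leads to the 5R series (the descriptor changes only because substituent priorities change). Compounds 1 and 3 are taken as catalogue materials.

## Route

Step 1
Reactants: 1 (S)-2,2-dimethyl-1,3-dioxolane-4-carbaldehyde
Product: 2 (R)-4-ethynyl-2,2-dimethyl-1,3-dioxolane
Conditions: dimethyl (1-diazo-2-oxopropyl)phosphonate, K2CO3, MeOH, 0 °C → rt; product kept as a concentrated solution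
Reagents that add atoms: dimethyl (1-diazo-2-oxopropyl)phosphonate, CC(=O)C(=[N+]=[N-])P(=O)(OC)OC
Why: Ohira–Bestmann form of the Seyferth–Gilbert homologation: methanolysis of the acetyl group releases the diazomethylphosphonate anion, which olefinates the aldehyde and loses N2 with a 1,2-hydrogen shift to the terminal alkyne; the mild carbonate conditions at 0 °C should leave the α-alkoxy stereocentre (future C5) untouched.

Step 2
Reactants: 2 (R)-4-ethynyl-2,2-dimethyl-1,3-dioxolane; 3 methyl (E)-3-iodoacrylate
Product: 4 methyl (2E)-5-[(4R)-2,2-dimethyl-1,3-dioxolan-4-yl]pent-2-en-4-ynoate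
Conditions: Pd(PPh3)2Cl2 (3 mol%), CuI (6 mol%), Et3N, THF, 0 °C → rt
Reagents that add atoms: none
Why: Sonogashira coupling of a terminal alkyne with an activated alkenyl iodide; oxidative addition to zerovalent palladium and reductive elimination both proceed with retention, so the E geometry of the future C1=C2 is carried over, and the neutral conditions leave the acetonide alone.

Step 3
Reactants: 4 methyl (2E)-5-[(4R)-2,2-dimethyl-1,3-dioxolan-4-yl]pent-2-en-4-ynoate
Product: 5 methyl (2E,4Z)-5-[(4R)-2,2-dimethyl-1,3-dioxolan-4-yl]penta-2,4-dienoate
Conditions: H2 (1 atm), Pd/CaCO3 poisoned with Pb(OAc)2, quinoline, EtOAc, rt, stopped after one equivalent of H2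
Reagents that add atoms: none
Why: Lindlar-type cis-semihydrogenation: syn delivery of hydrogen to the alkyne on the poisoned palladium surface gives the Z alkene that becomes C3=C4, and quinoline with monitored uptake should limit reduction of the conjugated diene.

Step 4
Reactants: 5 methyl (2E,4Z)-5-[(4R)-2,2-dimethyl-1,3-dioxolan-4-yl]penta-2,4-dienoate
Product: 6 methyl (2E,4Z,6R)-6,7-dihydroxyhepta-2,4-dienoate
Conditions: AcOH/H2O (4:1), rt → 40 °C
Reagents that add atoms: none
Why: Acid-catalysed hydrolysis of a terminal acetonide (acetal cleavage); aqueous acetic acid is too weak to isomerise the Z alkene or ionise the allylic C–O bond, and the stereocentre is not involved.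

Step 5
Reactants: 6 methyl (2E,4Z,6R)-6,7-dihydroxyhepta-2,4-dienoate
Product: 7 methyl (2E,4Z,6R)-6,7-bis[(triethylsilyl)oxy]hepta-2,4-dienoate
Conditions: TESCl (2.4 equiv), imidazole, CH2Cl2, 0 °C → rt
Reagents that add atoms: chlorotriethylsilane, CC[Si](CC)(CC)Cl
Why: Standard silylation of both hydroxyls (imidazole-promoted silyl ether formation); triethylsilyl is chosen because the primary ether can be oxidised directly in the next step and the secondary one can later be removed beside a bulkier silyl ether.

Step 6
Reactants: 7 methyl (2E,4Z,6R)-6,7-bis[(triethylsilyl)oxy]hepta-2,4-dienoate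
Product: 8 methyl (2E,4Z,6R)-7-oxo-6-[(triethylsilyl)oxy]hepta-2,4-dienoate
Conditions: (COCl)2, DMSO, CH2Cl2, −78 → −40 °C; iPr2NEt, −78 → −20 °C; cold pH 7 phosphate buffer; used at once
Reagents that add atoms: none
Why: Swern oxidation applied directly to a silyl ether: chlorodimethylsulfonium chloride attacks the unhindered primary silyl ether oxygen, chloride removes silicon, and the alkoxysulfonium salt collapses to the aldehyde on addition of base, while the more hindered secondary triethylsilyl ether should survive; the hindered amine and the cold buffered work-up are chosen because the aldehyde α-hydrogen (future C5) is also activated through the dienoate and would otherwise be lost with epimerisation.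

Step 7
Reactants: 8 methyl (2E,4Z,6R)-7-oxo-6-[(triethylsilyl)oxy]hepta-2,4-dienoate
Product: 9 methyl (5R,6R)-6-hydroxy-5-[(triethylsilyl)oxy]cyclohexa-1,3-diene-1-carboxylate
Conditions: PMe3 (1.0 equiv, 1 M in THF), t-AmOH, 0.02 M, 0 °C → rt
Reagents that add atoms: none
Why: Intramolecular Morita–Baylis–Hillman reaction, the closest known type being the trialkylphosphine-catalysed cyclisation of formyl-tethered enoates to cycloalkenol carboxylates. PMe3 adds reversibly to C2, the β-carbon of the dienoate, giving a phosphonium ester enolate in which the cis C3=C4 alkene is untouched and holds C6 within reach of C1. The enolate carbon C1 then adds to the aldehyde C6 in a 6-(enolexo)-exo-trig aldol closure that forms the C1–C6 bond and the only ring; proton transfer from C1 to the aldolate, relayed by the tertiary alcohol solvent, and E1cB loss of PMe3 from C2 restore C1=C2 in conjugation with C3=C4. The new stereocentre C6 is controlled by C5: in the half-chair transition state the C5–OSi bond and the aldehyde C=O lie anti, opposing their dipoles and keeping the bulky silyloxy group away from the incoming enolate, which places the new hydroxyl trans to O5, and because the aldol step is reversible before the slower elimination a cis aldolate can revert. The step needs 1,4- over 1,6-addition of the phosphine, retention of configuration at C5, and cyclisation over oligomerisation. The first is served by the substrate, since C4 is cis-substituted and flanked by the branched C5 whereas C2 is an unhindered CH; the second by a small, only moderately basic phosphine in a protic medium that protonates the aldolate quickly (which also suppresses silyl migration from O5 to O6); the third by high dilution and the ease of six-membered closure.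

Step 8
Reactants: 9 methyl (5R,6R)-6-hydroxy-5-[(triethylsilyl)oxy]cyclohexa-1,3-diene-1-carboxylate
Product: 10 methyl (5R,6R)-6-[(tert-butyldimethylsilyl)oxy]-5-[(triethylsilyl)oxy]cyclohexa-1,3-diene-1-carboxylate
Conditions: TBSOTf, 2,6-lutidine, CH2Cl2, −78 → 0 °C
Reagents that add atoms: tert-butyldimethylsilyl trifluoromethanesulfonate, CC(C)(C)[Si](C)(C)OS(=O)(=O)C(F)(F)F
Why: Silylation of a hindered secondary alcohol with a silyl triflate and a hindered pyridine base that is too weak to deprotonate C5; the tert-butyldimethylsilyl group is chosen to outlast both the hydride reduction and the later removal of the triethylsilyl group on O5.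

Step 9
Reactants: 10 methyl (5R,6R)-6-[(tert-butyldimethylsilyl)oxy]-5-[(triethylsilyl)oxy]cyclohexa-1,3-diene-1-carboxylate
Product: 12 [(5R,6R)-6-[(tert-butyldimethylsilyl)oxy]-5-[(triethylsilyl)oxy]cyclohexa-1,3-dien-1-yl]methanol, via silylated dienal 11 (not isolated)
Conditions: iBu2AlH (2.5 equiv), CH2Cl2, −78 → −40 °C; aq. potassium sodium tartrate
Reagents that add atoms: none
Why: 1,2-Reduction of a conjugated ester by the aluminium hydride; the hemiacetal aluminate of an unsaturated ester collapses to the aldehyde, which is reduced further to the allylic alcohol C7, and the neutral tartrate work-up spares the silyl ethers and the diene.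

Step 10
Reactants: 12 [(5R,6R)-6-[(tert-butyldimethylsilyl)oxy]-5-[(triethylsilyl)oxy]cyclohexa-1,3-dien-1-yl]methanol
Product: 13 (1R,6R)-6-[(tert-butyldimethylsilyl)oxy]-5-(hydroxymethyl)cyclohexa-2,4-dien-1-ol
Conditions: PPTS (0.2 equiv), MeOH/CH2Cl2, 0 °C
Reagents that add atoms: none
Why: Chemoselective acid-catalysed methanolysis of the secondary triethylsilyl ether, which is far more labile than the neighbouring tert-butyldimethylsilyl ether; the buffered pyridinium acid should be too mild to ionise the dienylic C5–O bond, and no base is present to drive silyl migration from O6 to O5.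

Step 11
Reactants: 13 (1R,6R)-6-[(tert-butyldimethylsilyl)oxy]-5-(hydroxymethyl)cyclohexa-2,4-dien-1-ol
Product: 14 [(5R,6R)-5-(benzoyloxy)-6-[(tert-butyldimethylsilyl)oxy]cyclohexa-1,3-dien-1-yl]methyl benzoate
Conditions: BzCl (2.4 equiv), pyridine, DMAP (0.1 equiv), CH2Cl2, 0 °C → rt
Reagents that add atoms: benzoyl chloride, O=C(Cl)c1ccccc1
Why: DMAP-catalysed acylation of the primary O7 and secondary O5 hydroxyls; O6 is blocked, so the pattern of two benzoates flanking one masked hydroxyl is fixed without any selectivity demand.

Step 12
Reactants: 14 [(5R,6R)-5-(benzoyloxy)-6-[(tert-butyldimethylsilyl)oxy]cyclohexa-1,3-dien-1-yl]methyl benzoate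
Product: 15 [(5R,6R)-5-(benzoyloxy)-6-hydroxycyclohexa-1,3-dien-1-yl]methyl benzoate
Conditions: HF·pyridine, pyridine, THF, 0 °C → rt; aq. NaHCO3
Reagents that add atoms: none
Why: Fluoride-mediated cleavage of the silyl ether, driven by Si–F bond formation, under buffered weakly acidic conditions; the absence of basic fluoride should avoid benzoyl migration from O5 to O6 and E1cB loss of benzoate, and the excess pyridine limits acid-induced ionisation at C5.

## Compound list

1 | (S)-2,2-dimethyl-1,3-dioxolane-4-carbaldehyde | O=C[C@@H]1COC(C)(C)O1 | starting material
2 | (R)-4-ethynyl-2,2-dimethyl-1,3-dioxolane | C#C[C@@H]1COC(C)(C)O1 | intermediate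
3 | methyl (E)-3-iodoacrylate | COC(=O)/C=C/I | starting material
4 | methyl (2E)-5-[(4R)-2,2-dimethyl-1,3-dioxolan-4-yl]pent-2-en-4-ynoate | COC(=O)/C=C/C#C[C@@H]1COC(C)(C)O1 | intermediate
5 | methyl (2E,4Z)-5-[(4R)-2,2-dimethyl-1,3-dioxolan-4-yl]penta-2,4-dienoate | COC(=O)/C=C/C=C\[C@@H]1COC(C)(C)O1 | intermediate
6 | methyl (2E,4Z,6R)-6,7-dihydroxyhepta-2,4-dienoate | COC(=O)/C=C/C=C\[C@@H](O)CO | intermediate
7 | methyl (2E,4Z,6R)-6,7-bis[(triethylsilyl)oxy]hepta-2,4-dienoate | COC(=O)/C=C/C=C\[C@@H](O[Si](CC)(CC)CC)CO[Si](CC)(CC)CC | intermediate
8 | methyl (2E,4Z,6R)-7-oxo-6-[(triethylsilyl)oxy]hepta-2,4-dienoate | O=C[C@H](O[Si](CC)(CC)CC)/C=C\C=C\C(=O)OC | intermediate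
9 | methyl (5R,6R)-6-hydroxy-5-[(triethylsilyl)oxy]cyclohexa-1,3-diene-1-carboxylate | COC(=O)C1=CC=C[C@@H](O[Si](CC)(CC)CC)[C@@H]1O | intermediate
10 | methyl (5R,6R)-6-[(tert-butyldimethylsilyl)oxy]-5-[(triethylsilyl)oxy]cyclohexa-1,3-diene-1-carboxylate | COC(=O)C1=CC=C[C@@H](O[Si](CC)(CC)CC)[C@@H]1O[Si](C)(C)C(C)(C)C | intermediate
11 | (5R,6R)-6-[(tert-butyldimethylsilyl)oxy]-5-[(triethylsilyl)oxy]cyclohexa-1,3-diene-1-carbaldehyde | O=CC1=CC=C[C@@H](O[Si](CC)(CC)CC)[C@@H]1O[Si](C)(C)C(C)(C)C | intermediate
12 | [(5R,6R)-6-[(tert-butyldimethylsilyl)oxy]-5-[(triethylsilyl)oxy]cyclohexa-1,3-dien-1-yl]methanol | OCC1=CC=C[C@@H](O[Si](CC)(CC)CC)[C@@H]1O[Si](C)(C)C(C)(C)C | intermediate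
13 | (1R,6R)-6-[(tert-butyldimethylsilyl)oxy]-5-(hydroxymethyl)cyclohexa-2,4-dien-1-ol | OCC1=CC=C[C@@H](O)[C@@H]1O[Si](C)(C)C(C)(C)C | intermediate
14 | [(5R,6R)-5-(benzoyloxy)-6-[(tert-butyldimethylsilyl)oxy]cyclohexa-1,3-dien-1-yl]methyl benzoate | O=C(OCC1=CC=C[C@@H](OC(=O)c2ccccc2)[C@@H]1O[Si](C)(C)C(C)(C)C)c1ccccc1 | intermediate
15 | [(5R,6R)-5-(benzoyloxy)-6-hydroxycyclohexa-1,3-dien-1-yl]methyl benzoate | O=C(OCC1=CC=C[C@@H](OC(=O)c2ccccc2)[C@@H]1O)c1ccccc1 | target

## Step count and least certain steps

Total step count: 12. Longest linear sequence: 12 steps (1 to 15); 3 enters at step 2.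

Step 7 (key step).
- What may go wrong: reversible addition of the phosphine at C4 instead of C2, followed by bond rotation and loss of the phosphine, would isomerise the C3=C4 alkene from Z to E and leave material that cannot cyclise. Enolisation of the aldehyde would epimerise C5 or move the alkene into conjugation. Base-induced elimination across C5/C6 would aromatise the product.
- Fallback (sets out from 8, returns at 9): the catalytic phosphine is replaced by a thiolate-triggered Michael–aldol sequence followed by sulfoxide elimination. PhSH with a catalytic amount of PhSLi in THF at −40 °C should add at C2 and close the resulting enolate onto C6 to give methyl (5R,6R)-6-hydroxy-2-(phenylsulfanyl)-5-[(triethylsilyl)oxy]cyclohex-3-ene-1-carboxylate F1 (a mixture at C1 and C2, both centres lost later). S-Oxidation with mCPBA at −78 °C would give methyl (5R,6R)-6-hydroxy-2-(phenylsulfinyl)-5-[(triethylsilyl)oxy]cyclohex-3-ene-1-carboxylate F2. Warming F2 in toluene over CaCO3 should eliminate benzenesulfenic acid towards the acidic C1–H and give 9. Sulfur is preferred to selenium because an allylic selenoxide would undergo the 2,3-shift faster than it eliminates.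

Step 6.
- What may go wrong: epimerisation at the future C5 while the amine is present, and partial cleavage of the secondary silyl ether if the mixture warms before the base is added.
- Fallback (sets out from 7, returns at 8): the operation is split so that no amine meets the aldehyde. Selective methanolysis of the primary silyl ether (PPTS, MeOH/CH2Cl2, −20 °C) would give methyl (2E,4Z,6R)-7-hydroxy-6-[(triethylsilyl)oxy]hepta-2,4-dienoate F3. Oxidation with Dess–Martin periodinane buffered with pyridine in CH2Cl2 at 0 °C would then give 8.

Step 3.
- What may go wrong: over-reduction of the conjugated diene and partial Z to E isomerisation on the catalyst surface.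
- Fallback (sets out from 1, returns at 5, replacing steps 1 to 3 and one step shorter): Stork–Zhao olefination of 1 with (iodomethyl)triphenylphosphonium iodide and NaN(SiMe3)2 in THF/DMPU at −78 °C would give (4R)-4-[(Z)-2-iodoethenyl]-2,2-dimethyl-1,3-dioxolane F4. A Heck reaction with methyl acrylate (Pd(OAc)2, Ag2CO3, DMF, rt) would build the E enoate with retention of the Z alkene. This is not the first choice because the Z selectivity of the olefination and the configurational stability of a Z-alkenylpalladium species are less assured than syn-hydrogenation.

Step 12.
- What may go wrong: slow cleavage of a hindered secondary silyl ether gives time for ionisation at C5 with loss of benzoic acid and aromatisation, or for benzoyl migration from O5 to O6.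
- Fallback (sets out from 13, returns at 15): silicon is removed before any benzoate is present, and a transient boronate takes over the role of the O6 protecting group. Bu4NF in THF at 0 °C would convert 13 into (1R,2R)-3-(hydroxymethyl)cyclohexa-3,5-diene-1,2-diol F5. PhB(OH)2 (1 equiv, CH2Cl2, molecular sieves) should bridge the 1,3-related O6 and O7 as (8R,8aR)-2-phenyl-8,8a-dihydro-4H-1,3,2-benzodioxaborinin-8-ol F6, since the trans O5/O6 pair cannot span boron without strain. Benzoylation of the free O5 (BzCl, pyridine, 0 °C) would give (8R,8aR)-2-phenyl-8,8a-dihydro-4H-1,3,2-benzodioxaborinin-8-yl benzoate F7. Exchange of boron to pinacol would release (1R,6R)-6-hydroxy-5-(hydroxymethyl)cyclohexa-2,4-dien-1-yl benzoate F8. Benzoylation of the primary hydroxyl in preference to the hindered O6–H (BzCl 1.05 equiv, 2,4,6-collidine, CH2Cl2, −78 → −40 °C) would give 15.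

## Further compounds

F1 | step 7 | methyl (5R,6R)-6-hydroxy-2-(phenylsulfanyl)-5-[(triethylsilyl)oxy]cyclohex-3-ene-1-carboxylate (mixture at C1 and C2) | COC(=O)C1C(Sc2ccccc2)C=C[C@@H](O[Si](CC)(CC)CC)[C@@H]1O
F2 | step 7 | methyl (5R,6R)-6-hydroxy-2-(phenylsulfinyl)-5-[(triethylsilyl)oxy]cyclohex-3-ene-1-carboxylate (mixture at C1, C2 and sulfur) | COC(=O)C1C(S(=O)c2ccccc2)C=C[C@@H](O[Si](CC)(CC)CC)[C@@H]1O
F3 | step 6 | methyl (2E,4Z,6R)-7-hydroxy-6-[(triethylsilyl)oxy]hepta-2,4-dienoate | COC(=O)/C=C/C=C\[C@@H](O[Si](CC)(CC)CC)CO
F4 | step 3 | (4R)-4-[(Z)-2-iodoethenyl]-2,2-dimethyl-1,3-dioxolane | I/C=C\[C@@H]1COC(C)(C)O1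
F5 | step 12 | (1R,2R)-3-(hydroxymethyl)cyclohexa-3,5-diene-1,2-diol | OCC1=CC=C[C@@H](O)[C@@H]1O
F6 | step 12 | (8R,8aR)-2-phenyl-8,8a-dihydro-4H-1,3,2-benzodioxaborinin-8-ol | B1(c2ccccc2)OCC2=CC=C[C@@H](O)[C@@H]2O1
F7 | step 12 | (8R,8aR)-2-phenyl-8,8a-dihydro-4H-1,3,2-benzodioxaborinin-8-yl benzoate | B1(c2ccccc2)OCC2=CC=C[C@@H](OC(=O)c3ccccc3)[C@@H]2O1
F8 | step 12 | (1R,6R)-6-hydroxy-5-(hydroxymethyl)cyclohexa-2,4-dien-1-yl benzoate | OCC1=CC=C[C@@H](OC(=O)c2ccccc2)[C@@H]1O
A1 | alternative 1 | (1R,2R)-cyclohexa-3,5-diene-1,2-diol | C1=CC=C[C@@H](O)[C@@H]1O
A2 | alternative 1 | (1R,6R)-6-{[(iodomethyl)dimethylsilyl]oxy}cyclohexa-2,4-dien-1-yl benzoate | C1=CC=C[C@@H](OC(=O)c2ccccc2)[C@@H]1O[Si](C)(C)CI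
A3 | alternative 1 | (7R,7aR)-2,2-dimethyl-2,3,7,7a-tetrahydro-1,2-benzoxasilol-7-yl benzoate | C[Si]1(C)CC2=CC=C[C@@H](OC(=O)c3ccccc3)[C@@H]2O1
A4 | alternative 2 | (1E,3E)-4-[(2R,5R)-2,5-diphenylpyrrolidin-1-yl]buta-1,3-dien-1-yl benzoate | O=C(O/C=C/C=C/N1[C@@H](c2ccccc2)CC[C@@H]1c1ccccc1)c1ccccc1
A5 | alternative 2 | (E)-3-[(triisopropylsilyl)oxy]prop-2-enal | O=C/C=C/O[Si](C(C)C)(C(C)C)C(C)C
A6 | alternative 2 | (5R,6R)-5-(benzoyloxy)-6-[(triisopropylsilyl)oxy]cyclohexa-1,3-diene-1-carbaldehyde | O=CC1=CC=C[C@@H](OC(=O)c2ccccc2)[C@@H]1O[Si](C(C)C)(C(C)C)C(C)C
A7 | alternative 3 | (3R,5R)-3,5-bis[(tert-butyldimethylsilyl)oxy]cyclopent-1-ene | C1=C[C@H](O[Si](C)(C)C(C)(C)C)C[C@H]1O[Si](C)(C)C(C)(C)C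
A8 | alternative 3 | (2R,4R)-6,6-dibromo-2,4-bis[(tert-butyldimethylsilyl)oxy]bicyclo[3.1.0]hexane, silyloxy groups trans, ring fusion as drawn | BrC1(Br)[C@@H]2[C@H](O[Si](C)(C)C(C)(C)C)C[C@@H](O[Si](C)(C)C(C)(C)C)[C@H]12
A9 | alternative 3 | (1S,4R,6R)-2-bromo-4,6-bis[(tert-butyldimethylsilyl)oxy]cyclohex-2-en-1-ol | BrC1=C[C@H](O[Si](C)(C)C(C)(C)C)C[C@@H](O[Si](C)(C)C(C)(C)C)[C@@H]1O
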